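Carbons are numbered C1 (lactone carbonyl) to C20 (terminal methyl) in every compound. TBS = tert-butyldimethylsilyl, Bn = benzyl.

## The problem

Target 26 is an unbranched C20 chain whose only ring is a six-membered enol lactone (4-hydroxy-5,6-dihydropyran-2-one, ring A) closed between O5 and C1. There is no carbocycle and no quaternary carbon, so the task is chain assembly and stereocontrol. Four secondary carbinol centres stand at C5, C7, C9 and C11 with the pattern C5/C7 syn, C7/C9 anti, C9/C11 syn and the absolute configuration 5R,7R,9S,11S. Each can steer its direct neighbour through a hydroxyl-directed ketone reduction, but nothing controls a 1,5 distance reliably, so at least two of them have to arrive already configured. Ring A is a vinylogous acid that opens with base and nucleophiles, every oxygen is β to another oxygen or to a carbonyl (retro-aldol and β-elimination), and a free C7 hydroxyl can add to a C3 ketone. The 1,3-dicarbonyl unit should therefore appear only at the end. The feature to exploit is C9: a carbinol carbon between two methylenes (C8, C10) that are in turn flanked by the carbinols C7 and C11. Read as a carbonyl carbon with two negative charges, C9 can open a C10–C11 epoxide and then a C7–C8 epoxide, so that both neighbouring stereocentres come from small chiral epoxides and only C9 remains to be set.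

## Retrosynthesis

**Ring A (26 ⇒ 25 ⇒ 24).** The O5–C1 acyl–oxygen bond is cut. The neighbouring cuts (C2–C3 by a Dieckmann-type closure, or C1–C2 by carbonylation) need a strong base on a polyoxygenated chain or leave an enol ether to be cleaved. The precursor 25 is an open-chain δ-hydroxy β-keto ester, carried as 24 with O5 and O11 silylated and O7/O9 tied in an acetonide. The forward step must free four hydroxyls and let O5 alone close onto C1; only O5 can form a six-membered lactone.

**C2–C3 (24 ⇒ 22 + 23).** Cutting between C2 and C3 lets C1–C2 come from ethyl diazoacetate 23 and makes C3 an aldehyde in 22. A cut at C3–C4 (acetoacetate dianion plus a C5 aldehyde) would create C5 anew and uncontrolled. The aldehyde 22 goes back through alcohol 21 to benzyl ether 20, so C3 travels through all organometallic steps as an inert ether. The forward homologation must be mild enough not to eliminate the C5 silyloxy group.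

**C9 stereocentre (20 ⇒ 19 ⇒ 18 ⇒ 17).** The C9–H bond is cut: the anti C7/C9 pair of diol 19 comes from hydroxyl-directed reduction of ketone 18. Building C9 by an aldol or allylation would need a reagent-controlled step, whereas here the neighbour does the work. Ketone 18 is the hydrolysis product of dithiane 17. The forward reduction requires that O7 be free and O11 masked, so that one hydroxyl alone delivers hydride. Acetonide 20 then protects the new diol for the oxidation at C3.

**Key cut (17 ⇒ 3 + 7 + 13).** The C9–C10 and C8–C9 bonds are cut, giving the one-carbon linchpin 3, epoxide 7 (C10–C20) and epoxide 13 (C3–C8). Cuts at C7–C8 or C10–C11 would be aldol-type and would create C7 or C11 in the coupling. Here C5, C7 and C11 arrive as finished centres and both new bonds are SN2 openings at CH2 carbons. The forward reaction must add the two epoxides one after the other and must leave O11 silylated and O7 free, which is what the previous paragraph asks for.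

**Epoxide 13 (13 ⇒ 12 ⇒ 11 ⇒ 10 ⇒ 9 ⇒ 8).** The O7–C8 epoxide bond is cut back to a chlorohydrin. The syn C5/C7 pair and the whole C3–C8 skeleton are contained in the commercial chloro acetonide ester 8, made on scale as a side-chain building block for HMG-CoA reductase inhibitors. The de novo route (asymmetric allylation, then iodocarbonate cyclization) needs five steps and two selective events; this one needs four and none. The forward steps are ester reduction without loss of chloride (9), benzylation (10), and exchange of the acetonide for epoxide and silyl ether (11, 12, 13).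

**Epoxide 7 (7 ⇒ 6 ⇒ 4 + 5).** The C12–C13 bond is cut: (S)-epichlorohydrin 4 supplies C10–C12 with C11 configured, and n-octylmagnesium bromide 5 supplies C13–C20. Resolution of the racemic epoxide would discard half the material. The forward steps are opening of 4 at its ring CH2 to chlorohydrin 6 and ring closure by loss of chloride; the C11–O bond is never broken.

**Linchpin (3 ⇒ 1).** The C9–Si bond is cut: lithiation and silylation of 1,3-dithiane 1.

## Roads not taken

**Alternative 1:** two-directional iodocarbonate closure.
- Cut: the C5–O and C11–O bonds, on a nine-carbon C2-symmetric anti diene-diol (C4–C12) carried as its bis(tert-butyl carbonate) A1.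
- Forward key step: IBr at low temperature; each carbonate oxygen closes on its iodonium ion to a six-membered cyclic carbonate, giving the bis(iodomethyl) bis-carbonate A2 with C5/C7 and C9/C11 syn.
- Merits: after A2 all four stereocentres are in place. C7 and C9 come from one catalytic asymmetric event and C5 and C11 by 1,3-induction in one flask, with no chiral building block bought.
- Weak points: A2 has a twofold axis, so C4 and C12 are equivalent, yet the target needs an octyl group at C12 and the C1–C3 unit at C4; mono-functionalization is statistical. C4 is an electrophile while C3 of the target is a carbonyl carbon, so an acyl-anion equivalent carrying C1–C2 is still required and must be unmasked. Two cyclizations must both be selective. After carbonate cleavage the four hydroxyls are pairwise alike and need fresh differentiation.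
- Comparison: in stereochemical economy A2 is better than the chosen plan, which buys three centres and still reduces a ketone for the fourth. The chosen plan sets against this that its two chain ends differ from the start, that O3, O5, O7 and O11 leave the coupling already differentiated, and that C3 arrives oxygenated for a one-step homologation.

**Alternative 2:** oxidative carbonylation of an alkyne.
- Cut: ring A at O5–C1 and C1–C2, with the C3 oxygen entering as a methoxy group. The precursor is the homopropargylic alcohol A3 (C2–C20, terminal alkyne C2≡C3, O5 free, O7 silylated, C9/C11 acetonide).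
- Forward key step: Pd(OCOCF3)2 with a bis(oxazoline) ligand, carbon monoxide, methanol and p-benzoquinone. Methanol adds at C3, CO is inserted at C2 and O5 captures the acyl palladium to give the 4-methoxy-5,6-dihydropyran-2-one A4.
- Merits: ring A and C1 are made in one catalytic step, which replaces debenzylation, oxidation and homologation. The lactone end is about two steps shorter than in the chosen plan.
- Weak points: A4 is the methyl ether of the target's enol. Cleaving a vinylogous ester needs hot aqueous acid or a hard nucleophile, at the very end and next to three hydroxyls, one of which (O7) can add to C3. A3 must already hold all four stereocentres, so this road says nothing about the chain. A terminal alkyne C–H would have to be masked during any dithiane anion chemistry, which returns steps.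
- Comparison: the alternative is shorter at the lactone end. The chosen plan sets against this that β-keto ester 24 gives the free enol lactone directly under mild base, with no dealkylation on the unprotected polyol and no acidic C–H in the coupling.

**Alternative 3:** diepoxide linchpin with two alkynes.
- Cut: C10–C11 and C5–C6. C6–C10 is the diepoxide A5 with C7 and C9 preset anti; C11–C20 is 1-decyne A6; C3–C5 is benzyl propargyl ether A7.
- Forward key step: the lithium acetylide of A6 with BF3·OEt2 opens A5 at C10, then the acetylide of A7 opens the second epoxide at C6, giving the diyne anti-diol A8 without ring closure.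
- Merits: also a convergent three-component union. The C7/C9 anti pair, which costs the chosen plan a reduction, is bought in one reagent. Both nucleophiles are cheap and need no protecting-group work.
- Weak points: C5 and C11 are alkyne carbons in A8, not carbinols. Each alkyne must be hydrated at the carbon nearer the existing hydroxyl (C11 not C12, C5 not C4), against the usual oxygen-assisted hydration through a five-membered ring, so a tethered hydrosilylation–oxidation is needed at each. Two syn-selective directed reductions then follow, so two stereocentres are set late instead of one. Mono-opening of A5 competes with double opening, and A5 is volatile and takes several steps. The C3 benzyl ether end-game is the same as here.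
- Comparison: the alternative has the simpler coupling partners. The chosen plan sets against this that three of four stereocentres enter as finished carbinols, that only one ketone is reduced, and that its directing hydroxyl is singled out by the coupling itself.

Key step: step 8

## Remarks

- 26 is drawn as the enol tautomer of the β-keto δ-lactone; the keto tautomer is taken to be the same substance.
- 8 is assumed to be bought as the single (4R,6S) stereoisomer.

## Route

Step 1
Reactants: 1 1,3-dithiane
Product: 3 2-(tert-butyldimethylsilyl)-1,3-dithiane, via 2-lithio-1,3-dithiane 2 (not isolated)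
Conditions: n-BuLi, THF, −30 °C; TBSCl, −78 °C → rt
Reagents that add atoms: tert-butyldimethylsilyl chloride, CC(C)(C)[Si](C)(C)Cl
Why: Corey–Seebach lithiation of the dithiane C2–H followed by C-silylation of the carbanion; a standard preparation that installs the silyl group which later migrates.

Step 2
Reactants: 4 (S)-epichlorohydrin; 5 n-octylmagnesium bromide
Product: 6 (2S)-1-chloroundecan-2-ol
Conditions: CuI (10 mol%), THF, −40 → 0 °C; NH4Cl (aq)
Reagents that add atoms: none
Why: Copper-catalysed Grignard opening of a terminal epoxide; the organocopper species attacks the unsubstituted ring carbon of 4 faster than it displaces chloride, so C12–C13 forms and the untouched C11–O bond carries the S configuration into 6.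

Step 3
Reactants: 6 (2S)-1-chloroundecan-2-ol
Product: 7 (2S)-2-nonyloxirane [(S)-1,2-epoxyundecane]
Conditions: KOH, MeOH, 0 °C → rt
Reagents that add atoms: none
Why: Halohydrin ring closure (intramolecular Williamson reaction): the C11 alkoxide displaces chloride at C10; no bond to the stereocentre is made or broken, so 7 is the S epoxide.

Step 4
Reactants: 8 tert-butyl 2-[(4R,6S)-6-(chloromethyl)-2,2-dimethyl-1,3-dioxan-4-yl]acetate
Product: 9 2-[(4S,6S)-6-(chloromethyl)-2,2-dimethyl-1,3-dioxan-4-yl]ethan-1-ol
Conditions: LiAlH4, THF, 0 °C; aqueous NaOH work-up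
Reagents that add atoms: none
Why: Hydride reduction of an ester to the primary alcohol (C3); at 0 °C LiAlH4 reduces the ester far faster than a primary chloride next to an oxygenated carbon, and the acetonide is inert (the descriptor at C5 changes by priority only).

Step 5
Reactants: 9 2-[(4S,6S)-6-(chloromethyl)-2,2-dimethyl-1,3-dioxan-4-yl]ethan-1-ol
Product: 10 (4S,6S)-4-[2-(benzyloxy)ethyl]-6-(chloromethyl)-2,2-dimethyl-1,3-dioxane
Conditions: NaH, BnBr, n-Bu4NI (cat.), THF, 0 °C → rt
Reagents that add atoms: benzyl bromide, BrCc1ccccc1
Why: Williamson etherification of the primary alkoxide under iodide catalysis; the hindered chloride is a much poorer electrophile than benzyl bromide and the acetal is base-stable.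

Step 6
Reactants: 10 (4S,6S)-4-[2-(benzyloxy)ethyl]-6-(chloromethyl)-2,2-dimethyl-1,3-dioxane
Product: 12 (2S)-4-(benzyloxy)-1-[(2S)-oxiran-2-yl]butan-2-ol, via chloro diol 11 (not isolated)
Conditions: CSA (cat.), MeOH, rt; then K2CO3, MeOH, rt
Reagents that add atoms: none
Why: Acid-catalysed transketalization to methanol frees the syn diol 11, and carbonate then closes the C7–C8 epoxide by displacement of chloride by O7 (halohydrin closure); O5 has no favourable path onto the epoxide (4-exo or 5-endo) and neither stereocentre is touched.

Step 7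
Reactants: 12 (2S)-4-(benzyloxy)-1-[(2S)-oxiran-2-yl]butan-2-ol
Product: 13 (2S)-2-[(2S)-4-(benzyloxy)-2-(tert-butyldimethylsilyloxy)butyl]oxirane
Conditions: TBSCl, imidazole, DMF, rt
Reagents that add atoms: tert-butyldimethylsilyl chloride, CC(C)(C)[Si](C)(C)Cl
Why: Standard silylation of a secondary alcohol with a silyl chloride and imidazole; the conditions are mild enough to leave the epoxide closed.

Step 8
Reactants: 3 2-(tert-butyldimethylsilyl)-1,3-dithiane; 7 (2S)-2-nonyloxirane; 13 (2S)-2-[(2S)-4-(benzyloxy)-2-(tert-butyldimethylsilyloxy)butyl]oxirane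
Product: 17 (2S,4S)-6-(benzyloxy)-4-(TBSO)-1-{2-[(2S)-2-(TBSO)undecyl]-1,3-dithian-2-yl}hexan-2-ol, via lithiated silyl dithiane 14 (not isolated), via C-silyl lithium alkoxide 15 (not isolated), via O-silyl lithiodithiane 16 (not isolated)
Conditions: t-BuLi, Et2O, −78 → −45 °C; 7, −78 → −25 °C; then 13, HMPA, Et2O, −78 °C → rt; NH4Cl (aq)
Reagents that add atoms: none
Why: Three-component silyl dithiane linchpin coupling (anion relay by 1,4-Brook rearrangement), a known reaction type for two different terminal epoxides. t-BuLi removes the C9 proton of 3, and anion 14 opens epoxide 7 by SN2 attack at the unsubstituted C10 to give alkoxide 15, which in ether keeps silicon on carbon. HMPA, added together with 13, loosens the lithium–oxygen ion pair, silicon migrates from C9 to O11 through a five-membered silicate, and the carbanion 16 released at C9 opens 13 at the unsubstituted C8. Two skeletal bonds form (C9–C10 and C8–C9); no ring is closed and no stereocentre is created, and C5, C7 and C11 are carried over because none of their bonds is touched. The step needs attack at the CH2 end of each epoxide, which the monosubstituted oxiranes secure, and one epoxide per stage, which the solvent switch secures by holding back the Brook shift until 13 is present; the silyl and benzyl ethers of 13 offer no acidic hydrogen and no carbonyl group. The order of addition leaves O11 silylated and O7 free, the differentiation on which step 10 depends.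

Step 9
Reactants: 17 (2S,4S)-6-(benzyloxy)-4-(TBSO)-1-{2-[(2S)-2-(TBSO)undecyl]-1,3-dithian-2-yl}hexan-2-ol
Product: 18 (3S,5S,9S)-1-(benzyloxy)-3,9-bis(TBSO)-5-hydroxyoctadecan-7-one
Conditions: Hg(ClO4)2, CaCO3, THF/H2O (5:1), 0 °C
Reagents that add atoms: water, O
Why: Thiophilic-metal-assisted hydrolysis of a thioketal: the mercury salt binds sulfur, water adds to the thionium ion and CaCO3 buffers the acid, so the silyl ethers, the benzyl ether and the β-hydroxy ketone survive the short exposure at 0 °C.

Step 10
Reactants: 18 (3S,5S,9S)-1-(benzyloxy)-3,9-bis(TBSO)-5-hydroxyoctadecan-7-one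
Product: 19 (3S,5R,7R,9S)-1-(benzyloxy)-3,9-bis(TBSO)octadecane-5,7-diol
Conditions: Me4NBH(OAc)3, MeCN/AcOH (1:1), −30 °C
Reagents that add atoms: none
Why: Evans–Saksena reduction: the free C7 hydroxyl exchanges an acetate on boron and the alkoxyborohydride delivers hydride through a chair-like six-membered transition state to the face that makes C9 anti to C7 (and so syn to C11); the silylated O11 cannot bind boron and does not compete.

Step 11
Reactants: 19 (3S,5R,7R,9S)-1-(benzyloxy)-3,9-bis(TBSO)octadecane-5,7-diol
Product: 20 (4R,6R)-4-[(2S)-4-(benzyloxy)-2-(TBSO)butyl]-6-[(2S)-2-(TBSO)undecyl]-2,2-dimethyl-1,3-dioxane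
Conditions: Me2C(OMe)2, PPTS (cat.), CH2Cl2, rt
Reagents that add atoms: 2,2-dimethoxypropane, COC(C)(C)OC
Why: Acid-catalysed acetonide formation by transketalization; it masks the anti 1,3-diol so that C3 can later be oxidized without lactol formation at O7, and the mild pyridinium acid spares the silyl ethers.

Step 12
Reactants: 20 (4R,6R)-4-[(2S)-4-(benzyloxy)-2-(TBSO)butyl]-6-[(2S)-2-(TBSO)undecyl]-2,2-dimethyl-1,3-dioxane
Product: 21 (3S)-3-(TBSO)-4-{(4R,6R)-6-[(2S)-2-(TBSO)undecyl]-2,2-dimethyl-1,3-dioxan-4-yl}butan-1-ol
Conditions: H2 (1 atm), Pd/C, EtOAc, rt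
Reagents that add atoms: none
Why: Catalytic hydrogenolysis of a benzyl ether; sulfur was removed in step 9, so the palladium is not poisoned, and in neutral ethyl acetate the acetonide and silyl ethers are untouched.

Step 13
Reactants: 21 (3S)-3-(TBSO)-4-{(4R,6R)-6-[(2S)-2-(TBSO)undecyl]-2,2-dimethyl-1,3-dioxan-4-yl}butan-1-ol
Product: 22 (3R)-3-(TBSO)-4-{(4R,6R)-6-[(2S)-2-(TBSO)undecyl]-2,2-dimethyl-1,3-dioxan-4-yl}butanal
Conditions: Dess–Martin periodinane, NaHCO3, CH2Cl2, 0 °C → rt
Reagents that add atoms: none
Why: Dess–Martin oxidation of a primary alcohol to the aldehyde under buffered, non-basic conditions, which avoids β-elimination of the C5 silyloxy group and over-oxidation (the C5 descriptor changes by priority only).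

Step 14
Reactants: 22 (3R)-3-(TBSO)-4-{(4R,6R)-6-[(2S)-2-(TBSO)undecyl]-2,2-dimethyl-1,3-dioxan-4-yl}butanal; 23 ethyl diazoacetate
Product: 24 ethyl (5R)-5-(TBSO)-6-{(4R,6R)-6-[(2S)-2-(TBSO)undecyl]-2,2-dimethyl-1,3-dioxan-4-yl}-3-oxohexanoate
Conditions: SnCl2 (10 mol%), CH2Cl2, rt
Reagents that add atoms: none
Why: Roskamp homologation: SnCl2 activates the aldehyde, the diazo carbon adds to C3, and a 1,2-hydride shift with loss of dinitrogen gives the β-keto ester directly; aliphatic β-silyloxy aldehydes are good substrates and the catalytic, weakly Lewis acidic conditions spare the acetonide.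

Step 15
Reactants: 24 ethyl (5R)-5-(TBSO)-6-{(4R,6R)-6-[(2S)-2-(TBSO)undecyl]-2,2-dimethyl-1,3-dioxan-4-yl}-3-oxohexanoate
Product: 26 (6R)-4-hydroxy-6-[(2R,4S,6S)-2,4,6-trihydroxypentadecyl]-5,6-dihydro-2H-pyran-2-one, via tetrahydroxy keto ester 25 (not isolated)
Conditions: HF (48% aq), MeCN, 0 °C → rt; concentrate; K2CO3, MeOH, rt; then 1 M HCl to pH 3
Reagents that add atoms: none
Why: Global acidic deprotection (fluoride-assisted desilylation and acetonide hydrolysis) followed by base-mediated lactonization of the δ-hydroxy β-keto ester; only O5 can form a six-membered lactone with C1, and the stabilized enolate of the vinylogous acid is the thermodynamic sink, so acidification should release 26 as its enol with no stereocentre touched.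

## Compound list

1 | 1,3-dithiane | C1CSCSC1 | starting material
2 | 2-lithio-1,3-dithiane (formed in the flask) | [Li]C1SCCCS1 | intermediate
3 | 2-(tert-butyldimethylsilyl)-1,3-dithiane | CC(C)(C)[Si](C)(C)C1SCCCS1 | intermediate
4 | (S)-epichlorohydrin [(2S)-2-(chloromethyl)oxirane] | ClC[C@@H]1CO1 | starting material
5 | n-octylmagnesium bromide | CCCCCCCC[Mg]Br | starting material
6 | (2S)-1-chloroundecan-2-ol | CCCCCCCCC[C@H](O)CCl | intermediate
7 | (2S)-2-nonyloxirane [(S)-1,2-epoxyundecane] | CCCCCCCCC[C@H]1CO1 | intermediate
8 | tert-butyl 2-[(4R,6S)-6-(chloromethyl)-2,2-dimethyl-1,3-dioxan-4-yl]acetate | ClC[C@@H]1C[C@H](CC(=O)OC(C)(C)C)OC(C)(C)O1 | starting material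
9 | 2-[(4S,6S)-6-(chloromethyl)-2,2-dimethyl-1,3-dioxan-4-yl]ethan-1-ol | ClC[C@@H]1C[C@H](CCO)OC(C)(C)O1 | intermediate
10 | (4S,6S)-4-[2-(benzyloxy)ethyl]-6-(chloromethyl)-2,2-dimethyl-1,3-dioxane | ClC[C@@H]1C[C@H](CCOCc2ccccc2)OC(C)(C)O1 | intermediate
11 | (2S,4S)-6-(benzyloxy)-1-chlorohexane-2,4-diol (formed in the flask) | ClC[C@@H](O)C[C@@H](O)CCOCc1ccccc1 | intermediate
12 | (2S)-4-(benzyloxy)-1-[(2S)-oxiran-2-yl]butan-2-ol | O1C[C@@H]1C[C@@H](O)CCOCc1ccccc1 | intermediate
13 | (2S)-2-[(2S)-4-(benzyloxy)-2-(tert-butyldimethylsilyloxy)butyl]oxirane | O1C[C@@H]1C[C@@H](O[Si](C)(C)C(C)(C)C)CCOCc1ccccc1 | intermediate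
14 | 2-lithio-2-(tert-butyldimethylsilyl)-1,3-dithiane (formed in the flask) | [Li]C1(SCCCS1)[Si](C)(C)C(C)(C)C | intermediate
15 | lithium (2S)-1-[2-(tert-butyldimethylsilyl)-1,3-dithian-2-yl]undecan-2-olate (formed in the flask) | CCCCCCCCC[C@H](O[Li])CC1(SCCCS1)[Si](C)(C)C(C)(C)C | intermediate
16 | 2-lithio-2-[(2S)-2-(tert-butyldimethylsilyloxy)undecyl]-1,3-dithiane (formed in the flask) | CCCCCCCCC[C@H](O[Si](C)(C)C(C)(C)C)CC1([Li])SCCCS1 | intermediate
17 | (2S,4S)-6-(benzyloxy)-4-(TBSO)-1-{2-[(2S)-2-(TBSO)undecyl]-1,3-dithian-2-yl}hexan-2-ol | CCCCCCCCC[C@H](O[Si](C)(C)C(C)(C)C)CC1(SCCCS1)C[C@@H](O)C[C@@H](O[Si](C)(C)C(C)(C)C)CCOCc1ccccc1 | intermediate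
18 | (3S,5S,9S)-1-(benzyloxy)-3,9-bis(TBSO)-5-hydroxyoctadecan-7-one | CCCCCCCCC[C@H](O[Si](C)(C)C(C)(C)C)CC(=O)C[C@@H](O)C[C@@H](O[Si](C)(C)C(C)(C)C)CCOCc1ccccc1 | intermediate
19 | (3S,5R,7R,9S)-1-(benzyloxy)-3,9-bis(TBSO)octadecane-5,7-diol | CCCCCCCCC[C@H](O[Si](C)(C)C(C)(C)C)C[C@H](O)C[C@@H](O)C[C@@H](O[Si](C)(C)C(C)(C)C)CCOCc1ccccc1 | intermediate
20 | (4R,6R)-4-[(2S)-4-(benzyloxy)-2-(TBSO)butyl]-6-[(2S)-2-(TBSO)undecyl]-2,2-dimethyl-1,3-dioxane | CCCCCCCCC[C@H](O[Si](C)(C)C(C)(C)C)C[C@H]1C[C@H](C[C@@H](O[Si](C)(C)C(C)(C)C)CCOCc2ccccc2)OC(C)(C)O1 | intermediate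
21 | (3S)-3-(TBSO)-4-{(4R,6R)-6-[(2S)-2-(TBSO)undecyl]-2,2-dimethyl-1,3-dioxan-4-yl}butan-1-ol | CCCCCCCCC[C@H](O[Si](C)(C)C(C)(C)C)C[C@H]1C[C@H](C[C@@H](O[Si](C)(C)C(C)(C)C)CCO)OC(C)(C)O1 | intermediate
22 | (3R)-3-(TBSO)-4-{(4R,6R)-6-[(2S)-2-(TBSO)undecyl]-2,2-dimethyl-1,3-dioxan-4-yl}butanal | CCCCCCCCC[C@H](O[Si](C)(C)C(C)(C)C)C[C@H]1C[C@H](C[C@@H](O[Si](C)(C)C(C)(C)C)CC=O)OC(C)(C)O1 | intermediate
23 | ethyl diazoacetate | CCOC(=O)C=[N+]=[N-] | starting material
24 | ethyl (5R)-5-(TBSO)-6-{(4R,6R)-6-[(2S)-2-(TBSO)undecyl]-2,2-dimethyl-1,3-dioxan-4-yl}-3-oxohexanoate | CCCCCCCCC[C@H](O[Si](C)(C)C(C)(C)C)C[C@H]1C[C@H](C[C@@H](O[Si](C)(C)C(C)(C)C)CC(=O)CC(=O)OCC)OC(C)(C)O1 | intermediate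
25 | ethyl (5R,7R,9S,11S)-5,7,9,11-tetrahydroxy-3-oxoicosanoate (formed in the flask) | CCCCCCCCC[C@H](O)C[C@H](O)C[C@@H](O)C[C@@H](O)CC(=O)CC(=O)OCC | intermediate
26 | (6R)-4-hydroxy-6-[(2R,4S,6S)-2,4,6-trihydroxypentadecyl]-5,6-dihydro-2H-pyran-2-one | CCCCCCCCC[C@H](O)C[C@H](O)C[C@@H](O)C[C@@H]1CC(O)=CC(=O)O1 | target

## Step count and risks

Total: 15 steps. Longest linear sequence: 12 steps (steps 4 to 15, from 8 to 26). Steps 1 and 2–3 are one- and two-step branches that join at step 8.

**Step 8 (key step).** The likely failure is mistimed silyl migration. If silicon moves before 13 is present, the relayed anion adds a second molecule of 7 or is quenched by proton transfer. If it lags, the hindered β-silyloxy epoxide 13 is opened only slowly and the anion decays. The fallback separates the two alkylations and replaces the Brook shift by direct deprotonation. It sets out from 1 and 7: 1 is lithiated (n-BuLi, THF) and opens 7 to give (2S)-1-(1,3-dithian-2-yl)undecan-2-ol F1. Silylation (TBSCl, imidazole) gives 2-[(2S)-2-(tert-butyldimethylsilyloxy)undecyl]-1,3-dithiane F2. Lithiation of F2 (t-BuLi, THF/HMPA, −78 °C) generates 16, and addition of 13 returns to the route at 17.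

**Step 15.** Two processes threaten. In the acidic stage the freed C7 hydroxyl can add to the C3 ketone and the hemiketal can dehydrate to a cyclic enol ether. In the basic stage retro-aldol cleavage at C4–C5 competes with lactonization. The fallback changes the order of events so that the lactone exists before O7 is released. It sets out from 24: buffered HF·pyridine (pyridine, THF) should remove only the two silyl ethers and give ethyl (5R)-5-hydroxy-6-{(4S,6S)-6-[(2S)-2-hydroxyundecyl]-2,2-dimethyl-1,3-dioxan-4-yl}-3-oxohexanoate F5. K2CO3 in MeOH closes ring A to the acetonide lactone (6R)-4-hydroxy-6-{[(4R,6S)-6-[(2S)-2-hydroxyundecyl]-2,2-dimethyl-1,3-dioxan-4-yl]methyl}-5,6-dihydro-2H-pyran-2-one F6. Aqueous acetic acid (40 °C) then hydrolyses the acetonide and returns to the route at 26.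

**Step 14.** The Lewis acid may trigger β-elimination of the C5 silyloxy group from the activated aldehyde, or partial opening of the acetonide. The fallback builds the C2–C3 bond by an aldol addition and adjusts the oxidation level afterwards. It sets out from 22: the lithium enolate of ethyl acetate (LiN(i-Pr)2, THF, −78 °C) adds to give ethyl (3RS,5S)-5-(TBSO)-6-{(4R,6R)-6-[(2S)-2-(TBSO)undecyl]-2,2-dimethyl-1,3-dioxan-4-yl}-3-hydroxyhexanoate F4 as a mixture of C3 epimers. Dess–Martin oxidation converges both epimers and returns to the route at 24.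

**Step 10.** Facial selectivity may be insufficient if hydride is delivered without prior binding of boron to O7, which would give the C9 epimer. The fallback uses an Evans–Tishchenko reduction, in which hydride comes from a samarium-bound hemiacetal formed on O7. It sets out from 18: acetaldehyde and SmI2 (cat.) in THF at −10 °C should give the anti diol monoacetate (3S,5R,7R,9S)-1-(benzyloxy)-3,9-bis(TBSO)-7-hydroxyoctadecan-5-yl acetate F3. Methanolysis (K2CO3, MeOH) returns to the route at 19.

## Further compounds

F1 | step 8 | (2S)-1-(1,3-dithian-2-yl)undecan-2-ol | CCCCCCCCC[C@H](O)CC1SCCCS1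
F2 | step 8 | 2-[(2S)-2-(tert-butyldimethylsilyloxy)undecyl]-1,3-dithiane | CCCCCCCCC[C@H](O[Si](C)(C)C(C)(C)C)CC1SCCCS1
F3 | step 10 | (3S,5R,7R,9S)-1-(benzyloxy)-3,9-bis(TBSO)-7-hydroxyoctadecan-5-yl acetate | CCCCCCCCC[C@H](O[Si](C)(C)C(C)(C)C)C[C@H](O)C[C@@H](OC(C)=O)C[C@@H](O[Si](C)(C)C(C)(C)C)CCOCc1ccccc1
F4 | step 14 | ethyl (3RS,5S)-5-(TBSO)-6-{(4R,6R)-6-[(2S)-2-(TBSO)undecyl]-2,2-dimethyl-1,3-dioxan-4-yl}-3-hydroxyhexanoate | CCCCCCCCC[C@H](O[Si](C)(C)C(C)(C)C)C[C@H]1C[C@H](C[C@@H](O[Si](C)(C)C(C)(C)C)CC(O)CC(=O)OCC)OC(C)(C)O1
F5 | step 15 | ethyl (5R)-5-hydroxy-6-{(4S,6S)-6-[(2S)-2-hydroxyundecyl]-2,2-dimethyl-1,3-dioxan-4-yl}-3-oxohexanoate | CCCCCCCCC[C@H](O)C[C@H]1C[C@H](C[C@@H](O)CC(=O)CC(=O)OCC)OC(C)(C)O1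
F6 | step 15 | (6R)-4-hydroxy-6-{[(4R,6S)-6-[(2S)-2-hydroxyundecyl]-2,2-dimethyl-1,3-dioxan-4-yl]methyl}-5,6-dihydro-2H-pyran-2-one | CCCCCCCCC[C@H](O)C[C@H]1C[C@H](C[C@@H]2CC(O)=CC(=O)O2)OC(C)(C)O1
A1 | alternative 1 | di-tert-butyl (4S,6S)-nona-1,8-diene-4,6-diyl bis(carbonate) | C=CC[C@H](OC(=O)OC(C)(C)C)C[C@@H](OC(=O)OC(C)(C)C)CC=C
A2 | alternative 1 | C4–C12 bis(iodomethyl) bis(cyclic carbonate), 4,4'-methylenebis[6-(iodomethyl)-1,3-dioxan-2-one] with C5, C7, C9 and C11 as in the target | IC[C@H]1C[C@H](OC(=O)O1)C[C@@H]2C[C@H](CI)OC(=O)O2
A3 | alternative 2 | C2–C20 homopropargylic alcohol with O5 free, O7 silylated and the C9/C11 acetonide | CCCCCCCCC[C@H]1C[C@H](OC(C)(C)O1)C[C@@H](O[Si](C)(C)C(C)(C)C)C[C@@H](O)CC#C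
A4 | alternative 2 | protected 4-methoxy-5,6-dihydropyran-2-one (C1–C20) | CCCCCCCCC[C@H]1C[C@H](OC(C)(C)O1)C[C@@H](O[Si](C)(C)C(C)(C)C)C[C@@H]2CC(OC)=CC(=O)O2
A5 | alternative 3 | (2R,4R)-1,2:4,5-diepoxypentane | C1O[C@@H]1C[C@@H]1CO1
A6 | alternative 3 | 1-decyne | C#CCCCCCCCC
A7 | alternative 3 | benzyl propargyl ether | C#CCOCc1ccccc1
A8 | alternative 3 | (5S,7S)-1-(benzyloxy)octadeca-2,9-diyne-5,7-diol | CCCCCCCCC#CC[C@H](O)C[C@@H](O)CC#CCOCc1ccccc1
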